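**Retrosynthetic overview**
1. The last operation is hydrogenolysis of an O4-benzyl ether. This ether masks the 4(1H)-quinolone as an aromatic 4-alkoxyquinoline during the fragment union.
2. The key disconnection is the side-chain bond C3'–C4' (C1' is the CH2 on ring carbon C2). Both carbons are generated as primary alkyl radicals from two carboxylic acids (as N-hydroxyphthalimide esters) and joined by a Ni-electrocatalytic doubly decarboxylative C(sp3)–C(sp3) coupling, a union of two carbons of like polarity.
3. The enabling feature is the unbranched, heteroatom-free (CH2)11 tether between C2 of the pyridone ring and the C12' ketone carbon. Cut at C3'–C4', it leaves two unstabilised primary CH2 termini: C3' lies three carbons from the ring (only 4-exo or 5-endo closures onto C2, C3 or N1 are open to it) and C4' lies eight carbons from the carbonyl. Adding one CO2H to each terminus maps the halves onto glutaric acid (C5) and undec-10-enoic acid (C11).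
4. Quinoline half: the benzene ring comes from aniline. The pyridone ring, the only ring formed, is closed by a Conrad–Limpach sequence on dimethyl 2-methoxy-3-oxoheptanedioate (crossed Claisen of methyl methoxyacetate with methyl glutaryl chloride).
5. Ketone half: Tsuji–Wacker oxidation of undec-10-enoic acid, with the ketone carried unprotected to the end.

Key step: step 9

Remark on the chemistry: the target has no stereocentre and no configurable double bond, so it is achiral and needs no enantiocontrol. It is drawn as the 4(1H)-quinolone tautomer.

**Step 1**
Reactants: 1 undec-10-enoic acid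
Product: 2 10-oxoundecanoic acid
Conditions: PdCl2 (5 mol %), CuCl (co-catalyst), O2 (1 atm), DMF/H2O, rt
Reagents that add atoms: water, O
Why: Tsuji–Wacker oxidation: Markovnikov hydroxypalladation of the terminal alkene followed by β-hydride elimination should give the methyl ketone, and a remote free carboxylic acid is tolerated under these conditions.

**Step 2**
Reactants: 2 10-oxoundecanoic acid
Product: 3 1,3-dioxoisoindolin-2-yl 10-oxoundecanoate
Conditions: N-hydroxyphthalimide, DIC, DMAP (cat.), CH2Cl2, 0 °C to rt
Reagents that add atoms: N-hydroxyphthalimide, O=C1c2ccccc2C(=O)N1O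
Why: Steglich-type carbodiimide esterification converts the acid into its redox-active N-hydroxyphthalimide ester, the methyl ketone being inert to DIC, DMAP and the weakly nucleophilic N-hydroxyimide.

**Step 3**
Reactants: 4 methyl methoxyacetate (2.2 equiv), 5 methyl 5-chloro-5-oxopentanoate (methyl glutaryl chloride)
Product: 7 dimethyl 2-methoxy-3-oxoheptanedioate (racemic), via the chelated lithium enolate of methyl methoxyacetate 6 (not isolated)
Conditions: LiHMDS (2.2 equiv), THF, −78 °C; then 5, −78 to −40 °C; aq. NH4Cl
Reagents that add atoms: none
Why: Crossed Claisen acylation: the preformed enolate 6 attacks the acid chloride far faster than any of the methyl esters, the second equivalent of 6 deprotonates the acidic β-keto ester as it forms and thereby blocks a second acylation, and the new C2 stereocentre is racemic, configurationally labile and erased in step 4.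

**Step 4**
Reactants: 7 dimethyl 2-methoxy-3-oxoheptanedioate, 8 aniline
Product: 9 dimethyl (2E)-2-methoxy-3-(phenylamino)hept-2-enedioate
Conditions: p-TsOH·H2O (2 mol %), cyclohexane, Dean–Stark, reflux
Reagents that add atoms: none
Why: First stage of the Conrad–Limpach synthesis: acid-catalysed condensation with azeotropic removal of water takes place at the ketone at about 80 °C, where attack on the esters (the Knorr anilide pathway) is slow, and should give the β-anilinoacrylate in its N–H···O=C hydrogen-bonded E form, whose geometry is of no consequence because it equilibrates on heating.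

**Step 5**
Reactants: 9 dimethyl (2E)-2-methoxy-3-(phenylamino)hept-2-enedioate
Product: 10 methyl 4-(3-methoxy-4-oxo-1,4-dihydroquinolin-2-yl)butanoate
Conditions: Ph2O, 250 °C, 15–20 min (9 added dropwise to the hot solvent, MeOH distilled off); cool, hexane
Reagents that add atoms: none
Why: Conrad–Limpach thermal cyclisation: loss of methanol from the conjugated ester and six-membered ring closure of C1 onto the ortho carbon of the N-phenyl ring, followed by tautomerisation, build the pyridone ring, and brief contact with the hot solvent is meant to spare the isolated ester.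

**Step 6**
Reactants: 10 methyl 4-(3-methoxy-4-oxo-1,4-dihydroquinolin-2-yl)butanoate
Product: 11 methyl 4-[4-(benzyloxy)-3-methoxyquinolin-2-yl]butanoate
Conditions: BnBr, K2CO3, DMF, 50 °C
Reagents that add atoms: benzyl bromide, BrCc1ccccc1
Why: Williamson-type alkylation of the ambident quinolonate: N1 is shielded by the C2 chain and the peri C8–H, so benzylation is expected at O4, as is usual for 2,3-disubstituted 4-quinolones, and gives the fully aromatic quinoline.

**Step 7**
Reactants: 11 methyl 4-[4-(benzyloxy)-3-methoxyquinolin-2-yl]butanoate
Product: 12 4-[4-(benzyloxy)-3-methoxyquinolin-2-yl]butanoic acid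
Conditions: LiOH·H2O, THF/MeOH/H2O, rt; then 1 M HCl to pH 4–5
Reagents that add atoms: lithium hydroxide, [Li+].[OH-]
Why: Standard saponification (BAc2) of the unhindered methyl ester; both aryl ethers are inert to hydroxide at room temperature and the amphoteric product is collected at its isoelectric pH.

**Step 8**
Reactants: 12 4-[4-(benzyloxy)-3-methoxyquinolin-2-yl]butanoic acid
Product: 13 1,3-dioxoisoindolin-2-yl 4-[4-(benzyloxy)-3-methoxyquinolin-2-yl]butanoate
Conditions: N-hydroxyphthalimide, DIC, DMAP (cat.), CH2Cl2, rt
Reagents that add atoms: N-hydroxyphthalimide, O=C1c2ccccc2C(=O)N1O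
Why: Steglich-type esterification as in step 2; with O4 benzylated there is no N–H or quinolone oxygen left that could intercept the activated acyl group.

**Step 9**
Reactants: 13 1,3-dioxoisoindolin-2-yl 4-[4-(benzyloxy)-3-methoxyquinolin-2-yl]butanoate (1 equiv), 3 1,3-dioxoisoindolin-2-yl 10-oxoundecanoate (3 equiv)
Product: 16 13-[4-(benzyloxy)-3-methoxyquinolin-2-yl]tridecan-2-one, via 3-[4-(benzyloxy)-3-methoxyquinolin-2-yl]propyl radical 14 (not isolated), via 9-oxodecyl radical 15 (not isolated)
Conditions: NiCl2·glyme (20 mol %), 2,2':6',2''-terpyridine-type tridentate ligand (20 mol %), NaI (electrolyte), DMF, undivided cell, Zn anode / RVC cathode, constant current, rt; aq. NH4Cl work-up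
Reagents that add atoms: none
Why: Low-valent nickel, regenerated at the cathode while the zinc anode dissolves, transfers one electron to each N-acyloxyphthalimide; the radical anions fragment to phthalimide anion, CO2 and the primary radicals 14 (C3') and 15 (C4'), which are captured one after the other at nickel to give a dialkylnickel(III) species that reductively eliminates the C3'–C4' bond. The closest known reaction type is the Ni-electrocatalytic doubly decarboxylative C(sp3)–C(sp3) cross-coupling of two redox-active esters (the reductive counterpart of a mixed Kolbe electrolysis), which is established for primary/primary pairs and for substrates carrying ketones and azines. No ring is closed and no stereocentre is created. The selectivity needed is cross- over homocoupling: two unhindered primary radicals are distinguished only statistically, so the cheap two-step ester 3 is used in threefold excess to channel the more valuable 13 into the cross product, and the homodimers, which carry no or two basic quinoline nitrogens against one in 16, should separate by acid extraction and chromatography. The substrate secures chemoselectivity: radical 14 can reach C2, C3 or N1 of its own ring only by 4-exo or 5-endo closure, the Minisci positions C2 and C4 are both substituted, the O4-benzyl group removes the acidic N–H and the nucleophilic quinolone oxygen that could attack an active ester, and the ketone sits eight carbons from C4'. Because the medium is reducing, the electron-rich alkoxyquinoline that would be oxidised at a Kolbe anode is untouched, and the quinoline ring, benzyl ether and ketone are reduced only at potentials far beyond that of the esters.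

**Step 10**
Reactants: 16 13-[4-(benzyloxy)-3-methoxyquinolin-2-yl]tridecan-2-one
Product: 17 3-methoxy-2-(12-oxotridecyl)quinolin-4(1H)-one (target)
Conditions: H2 (1 atm), 10 % Pd/C, EtOAc/EtOH, rt
Reagents that add atoms: none
Why: Catalytic hydrogenolysis of the benzylic C–O bond frees the C4 oxygen, which settles as the 4(1H)-quinolone tautomer, while the aliphatic ketone, the methyl ether and the hetero-ring are not reduced over Pd/C at 1 atm in a neutral solvent.

**Compound list**
1 | undec-10-enoic acid | C=CCCCCCCCCC(=O)O | starting material
2 | 10-oxoundecanoic acid | CC(=O)CCCCCCCCC(=O)O | intermediate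
3 | 1,3-dioxoisoindolin-2-yl 10-oxoundecanoate | CC(=O)CCCCCCCCC(=O)ON1C(=O)c2ccccc2C1=O | intermediate
4 | methyl methoxyacetate | COCC(=O)OC | starting material
5 | methyl 5-chloro-5-oxopentanoate | COC(=O)CCCC(=O)Cl | starting material
6 | chelated lithium enolate of methyl methoxyacetate (enolate O and α-OMe cis; not isolated) | [Li+].CO/C=C(\[O-])OC | intermediate
7 | dimethyl 2-methoxy-3-oxoheptanedioate (racemic, labile C2) | COC(=O)C(OC)C(=O)CCCC(=O)OC | intermediate
8 | aniline | Nc1ccccc1 | starting material
9 | dimethyl (2E)-2-methoxy-3-(phenylamino)hept-2-enedioate | COC(=O)/C(OC)=C(\Nc1ccccc1)CCCC(=O)OC | intermediate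
10 | methyl 4-(3-methoxy-4-oxo-1,4-dihydroquinolin-2-yl)butanoate | COC(=O)CCCc1[nH]c2ccccc2c(=O)c1OC | intermediate
11 | methyl 4-[4-(benzyloxy)-3-methoxyquinolin-2-yl]butanoate | COC(=O)CCCc1nc2ccccc2c(OCc2ccccc2)c1OC | intermediate
12 | 4-[4-(benzyloxy)-3-methoxyquinolin-2-yl]butanoic acid | OC(=O)CCCc1nc2ccccc2c(OCc2ccccc2)c1OC | intermediate
13 | 1,3-dioxoisoindolin-2-yl 4-[4-(benzyloxy)-3-methoxyquinolin-2-yl]butanoate | O=C(CCCc1nc2ccccc2c(OCc2ccccc2)c1OC)ON1C(=O)c2ccccc2C1=O | intermediate
14 | 3-[4-(benzyloxy)-3-methoxyquinolin-2-yl]propyl radical (not isolated) | [CH2]CCc1nc2ccccc2c(OCc2ccccc2)c1OC | intermediate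
15 | 9-oxodecyl radical (not isolated) | [CH2]CCCCCCCC(C)=O | intermediate
16 | 13-[4-(benzyloxy)-3-methoxyquinolin-2-yl]tridecan-2-one | CC(=O)CCCCCCCCCCCc1nc2ccccc2c(OCc2ccccc2)c1OC | intermediate
17 | 3-methoxy-2-(12-oxotridecyl)quinolin-4(1H)-one | COc1c(CCCCCCCCCCCC(C)=O)[nH]c2ccccc2c1=O | target

Total step count: 10
Longest linear sequence: 8 (steps 3–10)

**Steps most likely to fail**

Step 9. The radical from the limiting ester may be lost to homocoupling, hydrogen-atom abstraction or β-hydride elimination at nickel, so that cross-selectivity stays at or below the statistical limit. The fallback sets out from 3, uses 13, and comes back to the route at 16. It replaces one radical partner by a defined two-electron nucleophile. Visible-light iododecarboxylation of 3 (LiI, cat. PPh3, blue LED, acetone) should give 10-iododecan-2-one F1. Zinc insertion (activated Zn dust, LiCl, THF, 40 °C), which tolerates the ketone, should give (9-oxodecyl)zinc(II) iodide F2. A Ni-catalysed decarboxylative alkyl–alkyl Negishi coupling of F2 with 13 (NiCl2·glyme, 4,4'-di-tert-butyl-2,2'-bipyridine, THF/DMF, rt) forms the same C3'–C4' bond and delivers 16.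

Step 5. At 250 °C the enamine nitrogen may acylate itself with the remote ester (six-membered lactam closure), or the material may decompose before ring closure onto the arene. The fallback sets out from 8 and comes back at 10. It builds the pyridone ring under base instead of heat.
- Sugasawa ortho-acylation of 8 with methoxyacetonitrile (BCl3, AlCl3, 1,2-dichloroethane, reflux; aq. HCl) should give 1-(2-aminophenyl)-2-methoxyethan-1-one F3.
- Ring opening of glutaric anhydride by F3 (THF, rt to 50 °C) gives 5-{[2-(methoxyacetyl)phenyl]amino}-5-oxopentanoic acid F4.
- Camps cyclisation (NaOH, dioxane/H2O, 100 °C) follows. The enolate of the α-methoxy ketone attacks the anilide carbonyl, while the remote group is an unreactive carboxylate. This gives 4-(3-methoxy-4-oxo-1,4-dihydroquinolin-2-yl)butanoic acid F5.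
- Fischer esterification (MeOH, cat. H2SO4, reflux) returns to 10.

Step 3. Self-condensation of the glycolate enolate, O-acylation or a second acylation may consume the reactants. The fallback sets out from 5 and comes back at 7. It introduces the methoxy group after the carbon skeleton is in place.
- C-acylation of Meldrum's acid with 5 (pyridine, CH2Cl2, 0 °C) gives methyl 5-(2,2-dimethyl-4,6-dioxo-1,3-dioxan-5-ylidene)-5-hydroxypentanoate F6.
- Methanolysis (MeOH, reflux) gives dimethyl 3-oxoheptanedioate F7.
- Regitz diazo transfer (4-acetamidobenzenesulfonyl azide, Et3N, MeCN) gives dimethyl 2-diazo-3-oxoheptanedioate F8.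
- Rh2(OAc)4-catalysed O–H insertion of the carbenoid into methanol (CH2Cl2, rt) gives 7.

**Further compounds**
F1 | step 9 | 10-iododecan-2-one | CC(=O)CCCCCCCCI
F2 | step 9 | (9-oxodecyl)zinc(II) iodide | CC(=O)CCCCCCCC[Zn]I
F3 | step 5 | 1-(2-aminophenyl)-2-methoxyethan-1-one | COCC(=O)c1ccccc1N
F4 | step 5 | 5-{[2-(methoxyacetyl)phenyl]amino}-5-oxopentanoic acid | COCC(=O)c1ccccc1NC(=O)CCCC(=O)O
F5 | step 5 | 4-(3-methoxy-4-oxo-1,4-dihydroquinolin-2-yl)butanoic acid | COc1c(CCCC(=O)O)[nH]c2ccccc2c1=O
F6 | step 3 | methyl 5-(2,2-dimethyl-4,6-dioxo-1,3-dioxan-5-ylidene)-5-hydroxypentanoate | COC(=O)CCCC(O)=C1C(=O)OC(C)(C)OC1=O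
F7 | step 3 | dimethyl 3-oxoheptanedioate | COC(=O)CC(=O)CCCC(=O)OC
F8 | step 3 | dimethyl 2-diazo-3-oxoheptanedioate | COC(=O)C(=[N+]=[N-])C(=O)CCCC(=O)OC
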